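**Plan**
- Retrosynthesis: the C5 methoxy group is taken off first (back to the C4=C5 enone through its epoxide). The cyclohexadienone ring is then cut at C3a–C4 and C7–C7a into a lactone-derived silyl ketene acetal and 3-ethoxycyclobutanone. Last come the C3a allyl group and the lactone, which goes back to an anti-crotylation of 3,4,5-trimethoxybenzaldehyde.
- Enabling feature: in the ring O1–C2–C3–C3a–C7a, C7a is at the carboxyl oxidation level (O1–C7a=C7–C6=O is a vinylogous ester) and C3a is its α-carbon. That ring is therefore a masked γ-butyrolactone whose ketene acetal is nucleophilic at C3a and then electrophilic at C7a, the exact complement of the C4-electrophile/C7-nucleophile set free when a 3-alkoxycyclobutanone opens under strain release.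
- Forward order: the five-membered ring (as the lactone) first, then the allyl group at C3a, then the six-membered ring (C4 to C7) in one formal [4+2] event, then oxygenation of C5.
- Stereochemistry: C2 and C3 come from a reagent-controlled Brown (E)-crotylation. Quaternary C3a is set in the key step by attack anti to the C3 methyl group, so the allyl group, introduced earlier, ends up cis to that methyl.
- The methoxy group is added after the annulation because a 2-methoxy group on the cyclobutanone would be expected to steer ring opening to the wrong C–C bond.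

Key step: step 6

Remark: 3-ethoxycyclobutanone (10) is treated as a purchasable building block (otherwise it would be made from dichloroketene and ethyl vinyl ether followed by zinc dechlorination); the epoxide configuration in 14 is left open because both epoxide carbons become sp2 in step 8.

**Step 1**
Reactants: 1 3,4,5-trimethoxybenzaldehyde; 2 trans-2-butene
Product: 5 (1S,2S)-2-methyl-1-(3,4,5-trimethoxyphenyl)but-3-en-1-ol, via (E)-crotylpotassium 3 (not isolated), via (E)-crotyldiisopinocampheylborane 4 (not isolated)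
Conditions: 2, n-BuLi, KOt-Bu, THF, −78 to −45 °C; (−)-Ipc2BOMe [(+)-α-pinene series], −78 °C; BF3·OEt2; then 1, −78 °C; NaOH, H2O2, 0 °C to rt
Reagents that add atoms: none
Why: Brown asymmetric crotylboration: the chair transition state translates the E geometry into the anti relationship, and the isopinocampheyl groups of the (+)-α-pinene series should direct attack to the Si face of the aldehyde, setting both stereocentres as 1S,2S.

**Step 2**
Reactants: 5 (1S,2S)-2-methyl-1-(3,4,5-trimethoxyphenyl)but-3-en-1-ol
Product: 6 (1S,2S)-2-methyl-1-(3,4,5-trimethoxyphenyl)butane-1,4-diol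
Conditions: 9-BBN (2.2 equiv), THF, 0 °C to rt; NaOH, H2O2
Reagents that add atoms: hydrogen peroxide (OO)
Why: Hydroboration–oxidation: 9-BBN places boron on the terminal carbon of the monosubstituted alkene and oxidation gives the primary alcohol without touching the two existing stereocentres.

**Step 3**
Reactants: 6 (1S,2S)-2-methyl-1-(3,4,5-trimethoxyphenyl)butane-1,4-diol
Product: 7 (4S,5S)-4-methyl-5-(3,4,5-trimethoxyphenyl)dihydrofuran-2(3H)-one
Conditions: TEMPO (cat.), PhI(OAc)2, CH2Cl2, rt
Reagents that add atoms: none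
Why: TEMPO/PhI(OAc)2 oxidative lactonization: the oxoammonium species oxidizes the primary alcohol in preference to the secondary benzylic one, and the lactol that forms is oxidized on to the trans γ-lactone with no stereocentre involved.

**Step 4**
Reactants: 7 (4S,5S)-4-methyl-5-(3,4,5-trimethoxyphenyl)dihydrofuran-2(3H)-one
Product: 8 (3S,4S,5S)-3-allyl-4-methyl-5-(3,4,5-trimethoxyphenyl)dihydrofuran-2(3H)-one
Conditions: LiN(i-Pr)2, THF, −78 °C; allyl bromide, −78 to −40 °C
Reagents that add atoms: allyl bromide (C=CCBr)
Why: Lactone enolate alkylation: the lithium enolate should be allylated on the face opposite the adjacent C4 methyl group, and since this centre is erased in step 5 its configuration is of no consequence.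

**Step 5**
Reactants: 8 (3S,4S,5S)-3-allyl-4-methyl-5-(3,4,5-trimethoxyphenyl)dihydrofuran-2(3H)-one
Product: 9 tert-butyl{[(4S,5S)-3-allyl-4-methyl-5-(3,4,5-trimethoxyphenyl)-4,5-dihydrofuran-2-yl]oxy}dimethylsilane
Conditions: LiN(i-Pr)2, THF, −78 °C; TBSCl, DMPU, −78 °C to rt; non-aqueous work-up
Reagents that add atoms: tert-butyldimethylsilyl chloride (CC(C)(C)[Si](C)(C)Cl)
Why: O-Silylation of a lactone enolate with a hard silicon electrophile in the presence of a polar cosolvent should give the cyclic tetrasubstituted silyl ketene acetal, in which the ring fixes the geometry and only the C4/C5 stereocentres remain.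

**Step 6**
Reactants: 9 tert-butyl{[(4S,5S)-3-allyl-4-methyl-5-(3,4,5-trimethoxyphenyl)-4,5-dihydrofuran-2-yl]oxy}dimethylsilane; 10 3-ethoxycyclobutanone
Product: 13 (2S,3S,3aS)-3a-allyl-3-methyl-2-(3,4,5-trimethoxyphenyl)-3,3a-dihydrobenzofuran-6(2H)-one, via 7a-silyloxy-4-ethoxy cyclohexanone adduct 11 (not isolated), via 4-ethoxy enone 12 (not isolated)
Conditions: 10, EtAlCl2 (1.2 equiv), CH2Cl2, −78 °C; add 9, −78 to −40 °C; aq NaHCO3; then KOt-Bu (0.2 equiv), THF, 0 °C to rt
Reagents that add atoms: none
Why: Proposed new method: EtAlCl2 binds the carbonyl group of 10 and, pushed by the ethoxy lone pair and by release of ring strain, one of the two equivalent C–C bonds at the ethoxy carbon breaks to an oxocarbenium/aluminium enolate 1,4-zwitterion; the nucleophilic carbon of 9 (future C3a) adds to the oxocarbenium carbon (C4), the enolate carbon (C7) then adds to the silyloxy-dioxocarbenium carbon (C7a) to give 11, and loss of silanol (to 12) followed by base-mediated E1cB loss of ethanol gives the cross-conjugated dienone. The closest known reaction type is the Lewis-acid-promoted formal [4+2] cycloaddition of 3-alkoxycyclobutanones with silyl enol ethers, aldehydes or allylsilanes; a lactone-derived silyl ketene acetal as the two-carbon partner and the creation of a quaternary carbon are new. The six-membered ring closes by a 6-(enolendo)-exo-trig Claisen-type attack, which is stereoelectronically favoured. The only lasting new stereocentre, quaternary C3a, is set in the first bond formation by approach of the electrophile to the face of the dihydrofuran anti to the adjacent C3 methyl group, which leaves the allyl group cis to that methyl as in the target, while the centres at C4 and C7a are destroyed in the eliminations. The step needs C-alkylation by the ring-opened species in preference to Mukaiyama addition to the intact strained ketone, and ring closure in preference to loss of the silyl group; pre-complexing 10 with EtAlCl2 before 9 is added, the symmetry of 10 (no regiochemical choice in the ring opening) and the robust tert-butyldimethylsilyl group are meant to secure this.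

**Step 7**
Reactants: 13 (2S,3S,3aS)-3a-allyl-3-methyl-2-(3,4,5-trimethoxyphenyl)-3,3a-dihydrobenzofuran-6(2H)-one
Product: 14 (2S,3S,3aR)-3a-allyl-4,5-epoxy-3-methyl-2-(3,4,5-trimethoxyphenyl)-3,3a,4,5-tetrahydrobenzofuran-6(2H)-one (epoxide face not controlled)
Conditions: t-BuOOH (decane solution), DBU, CH2Cl2, 0 °C to rt
Reagents that add atoms: tert-butyl hydroperoxide (CC(C)(C)OO)
Why: Weitz–Scheffer nucleophilic epoxidation: the peroxide anion should add to C4 of the simple enone, which is far more electrophilic than the donor-substituted C7=C7a bond of the vinylogous ester or the isolated allyl alkene, and the two uncontrolled epoxide centres are both removed in step 8.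

**Step 8**
Reactants: 14 (2S,3S,3aR)-3a-allyl-4,5-epoxy-3-methyl-2-(3,4,5-trimethoxyphenyl)-3,3a,4,5-tetrahydrobenzofuran-6(2H)-one
Product: 15 (2S,3S,3aR)-3a-allyl-5-methoxy-3-methyl-2-(3,4,5-trimethoxyphenyl)-3,3a-dihydrobenzofuran-6(2H)-one
Conditions: NaOMe (0.5 equiv), MeOH, 50 °C
Reagents that add atoms: sodium methoxide ([Na+].[O-]C) in methanol (CO)
Why: Known conversion of an α,β-epoxy ketone into an α-methoxy enone: methoxide should open the epoxide at C5 (α to the carbonyl group and, unlike C4, not neopentyl) and the resulting β-hydroxy ketone should dehydrate by E1cB to the C4=C5 enol ether, leaving C2, C3 and C3a untouched.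

**Compound list**
1 | 3,4,5-trimethoxybenzaldehyde | COc1cc(C=O)cc(OC)c1OC | starting material
2 | trans-2-butene | C/C=C/C | starting material
3 | (E)-crotylpotassium | [K+].C/C=C/[CH2-] | intermediate
4 | (E)-but-2-en-1-ylbis[(1R,2S,3R,5R)-2,6,6-trimethylbicyclo[3.1.1]heptan-3-yl]borane, the (E)-crotyldiisopinocampheylborane of the (+)-α-pinene series | C/C=C/CB([C@@H]1C[C@@H]2C[C@H]([C@H]1C)C2(C)C)[C@@H]1C[C@@H]2C[C@H]([C@H]1C)C2(C)C | intermediate
5 | (1S,2S)-2-methyl-1-(3,4,5-trimethoxyphenyl)but-3-en-1-ol | O[C@H](c1cc(OC)c(OC)c(OC)c1)[C@H](C=C)C | intermediate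
6 | (1S,2S)-2-methyl-1-(3,4,5-trimethoxyphenyl)butane-1,4-diol | O[C@H](c1cc(OC)c(OC)c(OC)c1)[C@H](CCO)C | intermediate
7 | (4S,5S)-4-methyl-5-(3,4,5-trimethoxyphenyl)dihydrofuran-2(3H)-one | O=C1O[C@H](c2cc(OC)c(OC)c(OC)c2)[C@@H](C)C1 | intermediate
8 | (3S,4S,5S)-3-allyl-4-methyl-5-(3,4,5-trimethoxyphenyl)dihydrofuran-2(3H)-one | C=CC[C@@H]1C(=O)O[C@H](c2cc(OC)c(OC)c(OC)c2)[C@H]1C | intermediate
9 | tert-butyl{[(4S,5S)-3-allyl-4-methyl-5-(3,4,5-trimethoxyphenyl)-4,5-dihydrofuran-2-yl]oxy}dimethylsilane | C=CCC1=C(O[Si](C)(C)C(C)(C)C)O[C@H](c2cc(OC)c(OC)c(OC)c2)[C@H]1C | intermediate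
10 | 3-ethoxycyclobutanone | CCOC1CC(=O)C1 | starting material
11 | (2S,3S,3aR)-3a-allyl-7a-(tert-butyldimethylsilyloxy)-4-ethoxy-3-methyl-2-(3,4,5-trimethoxyphenyl)hexahydrobenzofuran-6(2H)-one (mixture at C4 and C7a) | C=CC[C@@]12C(OCC)CC(=O)CC1(O[Si](C)(C)C(C)(C)C)O[C@H](c3cc(OC)c(OC)c(OC)c3)[C@H]2C | intermediate
12 | (2S,3S,3aR)-3a-allyl-4-ethoxy-3-methyl-2-(3,4,5-trimethoxyphenyl)-3,3a,4,5-tetrahydrobenzofuran-6(2H)-one (C4 epimers) | C=CC[C@@]12C(OCC)CC(=O)C=C1O[C@H](c3cc(OC)c(OC)c(OC)c3)[C@H]2C | intermediate
13 | (2S,3S,3aS)-3a-allyl-3-methyl-2-(3,4,5-trimethoxyphenyl)-3,3a-dihydrobenzofuran-6(2H)-one | C=CC[C@@]12C=CC(=O)C=C1O[C@H](c3cc(OC)c(OC)c(OC)c3)[C@H]2C | intermediate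
14 | (2S,3S,3aR)-3a-allyl-4,5-epoxy-3-methyl-2-(3,4,5-trimethoxyphenyl)-3,3a,4,5-tetrahydrobenzofuran-6(2H)-one (epoxide face not controlled) | C=CC[C@@]12C3OC3C(=O)C=C1O[C@H](c4cc(OC)c(OC)c(OC)c4)[C@H]2C | intermediate
15 | (2S,3S,3aR)-3a-allyl-5-methoxy-3-methyl-2-(3,4,5-trimethoxyphenyl)-3,3a-dihydrobenzofuran-6(2H)-one | C=CC[C@@]12C=C(OC)C(=O)C=C1O[C@H](c3cc(OC)c(OC)c(OC)c3)[C@H]2C | target

Total step count: 8. Longest linear sequence: 8 steps (1 to 15); 10 enters at step 6.

**Steps most likely to fail**

Step 6 (Proposed new method). The unsubstituted cyclobutanone may open sluggishly, the ketene acetal may add to the intact ketone carbonyl group instead, or the silyl group may be lost before the ring closes. The fallback builds the same ring stepwise with known reactions, setting out from 9 and coming back at 13. A Mukaiyama-type alkylation of 9 with 4,4-dimethoxybutan-2-one (TMSOTf cat., CH2Cl2, −78 °C) should form the quaternary centre with the same anti-to-methyl facial control and give the keto lactone (3R,4S,5S)-3-allyl-3-(1-methoxy-3-oxobutyl)-4-methyl-5-(3,4,5-trimethoxyphenyl)dihydrofuran-2(3H)-one F1. Kinetic enolization of its methyl ketone (LiN(SiMe3)2, THF, −78 to 0 °C) and intramolecular Claisen condensation onto the lactone carbonyl group should open the lactone to the hydroxy diketone (4R)-4-allyl-4-[(1S,2S)-1-hydroxy-1-(3,4,5-trimethoxyphenyl)propan-2-yl]-5-methoxycyclohexane-1,3-dione F2. Mild acid (PPTS, toluene, 60 °C) should then re-close the five-membered ring as the vinylogous ester, and catalytic KOt-Bu should eliminate methanol to give 13.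

Step 8. Methoxide may add to C7a and open the vinylogous ester with loss of the C2 alkoxide, or attack the wrong epoxide carbon. The fallback sets out from 14 and comes back at 15. Aqueous LiOH in THF followed by mild acidification should isomerize the epoxy ketone to the diosphenol (2S,3S,3aR)-3a-allyl-5-hydroxy-3-methyl-2-(3,4,5-trimethoxyphenyl)-3,3a-dihydrobenzofuran-6(2H)-one F5; any hydroxide adduct at C7a reverts to the same ring on acidification. O-Methylation of the acidic enol (MeI, K2CO3, acetone) then gives 15.

Step 7. The peroxide anion or the base may add to the vinylogous ester carbon C7a, or addition to the neopentyl β-carbon C4 may be too slow. The fallback avoids the epoxide, setting out from 13 and coming back at 15. Conjugate reduction of the C4=C5 enone with LiBH(s-Bu)3 (THF, −78 °C) and oxidation of the resulting enolate in the flask with 2-(phenylsulfonyl)-3-phenyloxaziridine should give (2S,3S,3aS)-3a-allyl-5-hydroxy-3-methyl-2-(3,4,5-trimethoxyphenyl)-3,3a,4,5-tetrahydrobenzofuran-6(2H)-one F3 (C5 epimers). O-Methylation (MeI, Ag2O) should give the 5-methoxy ketone (2S,3S,3aS)-3a-allyl-5-methoxy-3-methyl-2-(3,4,5-trimethoxyphenyl)-3,3a,4,5-tetrahydrobenzofuran-6(2H)-one F4. Saegusa–Ito dehydrogenation (LiN(SiMe3)2, TMSCl; then Pd(OAc)2, MeCN) should then restore the C4=C5 double bond, since C5 is the only enolizable position, and give 15.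

**Further compounds**
F1 | step 6 | (3R,4S,5S)-3-allyl-3-(1-methoxy-3-oxobutyl)-4-methyl-5-(3,4,5-trimethoxyphenyl)dihydrofuran-2(3H)-one | C=CC[C@@]1(C(OC)CC(C)=O)C(=O)O[C@H](c2cc(OC)c(OC)c(OC)c2)[C@H]1C
F2 | step 6 | (4R)-4-allyl-4-[(1S,2S)-1-hydroxy-1-(3,4,5-trimethoxyphenyl)propan-2-yl]-5-methoxycyclohexane-1,3-dione | C=CC[C@@]1([C@H](C)[C@H](O)c2cc(OC)c(OC)c(OC)c2)C(OC)CC(=O)CC1=O
F3 | step 7 | (2S,3S,3aS)-3a-allyl-5-hydroxy-3-methyl-2-(3,4,5-trimethoxyphenyl)-3,3a,4,5-tetrahydrobenzofuran-6(2H)-one | C=CC[C@@]12CC(O)C(=O)C=C1O[C@H](c3cc(OC)c(OC)c(OC)c3)[C@H]2C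
F4 | step 7 | (2S,3S,3aS)-3a-allyl-5-methoxy-3-methyl-2-(3,4,5-trimethoxyphenyl)-3,3a,4,5-tetrahydrobenzofuran-6(2H)-one | C=CC[C@@]12CC(OC)C(=O)C=C1O[C@H](c3cc(OC)c(OC)c(OC)c3)[C@H]2C
F5 | step 8 | (2S,3S,3aR)-3a-allyl-5-hydroxy-3-methyl-2-(3,4,5-trimethoxyphenyl)-3,3a-dihydrobenzofuran-6(2H)-one | C=CC[C@@]12C=C(O)C(=O)C=C1O[C@H](c3cc(OC)c(OC)c(OC)c3)[C@H]2C
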